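## Retrosynthetic overview
1. There is one ring, the furan. It is formed once, in step 2, before the polar head group is attached.
2. Key disconnection: the furan O–C2 bond. This opens the ring to a (Z)-4-hydroxy-enone, which is generated in the flask from a tiglyl-type (E)-enone and butanal and closes by C–O bond formation with loss of water.
3. The ketone C(=O)–CH2 bond leads back to a furyldecyl Grignard reagent and an L-serine-derived Weinreb amide. The single stereocentre is bought with L-serine.
4. The (E)-enone leads back to 11-bromoundecanoic acid and but-2-yne.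

Assumption: the alkyl run in the SMILES is read as ten CH2 groups followed by the ketone carbon, and the four starting materials are catalogue items.

## Route

Step 1
Reactants: 1 11-bromoundecanoic acid; 2 but-2-yne
Product: 5 (E)-14-bromo-3-methyltetradec-2-en-4-one, via 11-bromoundecanoyl chloride 3 (not isolated), via butenylzirconocene chloride 4 (not isolated)
Conditions: (a) 1, (COCl)2, DMF (cat.), CH2Cl2, 0 °C to rt, evaporate; (b) 2, Cp2Zr(H)Cl, THF, 0 °C to rt; (c) add 3 to 4, CuBr·SMe2 (10 mol %), THF, 0 °C to rt
Reagents that add atoms: none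
Why: Acid chloride formation, syn-hydrozirconation and copper-catalysed acylation of the alkenylzirconocene: the symmetrical alkyne leaves no regiochemical choice, syn addition of Zr–H followed by acylation with retention gives only the (E)-enone with its β-hydrogen cis to the carbonyl group, and the primary bromide is inert to all reagents.

Step 2
Reactants: 5 (E)-14-bromo-3-methyltetradec-2-en-4-one; 6 butanal
Product: 8 2-(10-bromodecyl)-3,4-dimethyl-5-propylfuran, via (Z)-4-hydroxyenone 7 (not isolated)
Conditions: [Cp*Co(C6H6)][B(C6F5)4]2 (10 mol %), PivOH (20 mol %), 6 (3 equiv, slow addition), 4 Å MS, 1,2-dichloroethane, 100 °C, sealed tube, Ar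
Reagents that add atoms: none
Why: Proposed new method: a dehydrative annulation of a plain enone with an aldehyde, in which the ketone oxygen itself steers the cationic Cp*Co catalyst (trivalent cobalt) to the β-C–H bond cis to the acyl group (pivalate-assisted metalation to a five-membered cobaltacycle); butanal then inserts reversibly into the Co–C bond, the cobalt alkoxide oxygen attacks the cobalt-activated ketone carbon so that the new O–C2 bond closes the furan ring, and loss of water to the aromatic ring pulls the uphill C–H addition forward; both alkene carbons carry methyl, so there is no regiochemical choice and no stereocentre survives; closest known reaction type: cobalt- or rhodium-catalysed addition of the alkenyl C–H bond of α,β-unsaturated O-methyl oximes to aldehydes with cyclisation to furans, here run without the auxiliary nitrogen group.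

Step 3
Reactants: 8 2-(10-bromodecyl)-3,4-dimethyl-5-propylfuran; 9 methyl N-acetyl-L-serinate
Product: 12 N-[(2S)-13-(3,4-dimethyl-5-propylfuran-2-yl)-1-hydroxy-3-oxotridecan-2-yl]acetamide, via serine Weinreb amide 10 (not isolated), via furyldecylmagnesium bromide 11 (not isolated)
Conditions: (a) 8, Mg turnings, THF, 45 °C; (b) 9 (1.3 equiv), MeNHOMe·HCl (2 equiv), iPrMgCl (6.6 equiv), THF, −20 to −5 °C; (c) add (a) to (b), −20 °C to rt; pour into cold sat. aq. NH4Cl; work up under Ar
Reagents that add atoms: none
Why: Weinreb ketone synthesis run in one pot: Me(MeO)NMgCl turns the ester into the amide, the O–H and N–H are held as magnesium salts (which also shields the α-proton, so the (S)-centre bought with L-serine is carried over unchanged), and the chelated tetrahedral adduct of 11 cannot add a second time and collapses to the ketone only on quenching.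

## Compound list
1 | 11-bromoundecanoic acid | OC(=O)CCCCCCCCCCBr | starting material
2 | but-2-yne | CC#CC | starting material
3 | 11-bromoundecanoyl chloride | ClC(=O)CCCCCCCCCCBr | intermediate
4 | chlorobis(cyclopentadienyl)[(E)-but-2-en-2-yl]zirconium | C/C=C(\C)[Zr](Cl)(C1C=CC=C1)C1C=CC=C1 | intermediate
5 | (E)-14-bromo-3-methyltetradec-2-en-4-one | C/C=C(\C)C(=O)CCCCCCCCCCBr | intermediate
6 | butanal | CCCC=O | starting material
7 | (Z)-17-bromo-4-hydroxy-5,6-dimethylheptadec-5-en-7-one (racemic carbinol) | CCCC(O)/C(C)=C(C)\C(=O)CCCCCCCCCCBr | intermediate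
8 | 2-(10-bromodecyl)-3,4-dimethyl-5-propylfuran | CCCc1oc(CCCCCCCCCCBr)c(C)c1C | intermediate
9 | methyl N-acetyl-L-serinate, (S) | CC(=O)N[C@@H](CO)C(=O)OC | starting material
10 | (S)-2-acetamido-3-hydroxy-N-methoxy-N-methylpropanamide | CC(=O)N[C@@H](CO)C(=O)N(C)OC | intermediate
11 | [10-(3,4-dimethyl-5-propylfuran-2-yl)decyl]magnesium bromide | CCCc1oc(CCCCCCCCCC[Mg]Br)c(C)c1C | intermediate
12 | N-[(2S)-13-(3,4-dimethyl-5-propylfuran-2-yl)-1-hydroxy-3-oxotridecan-2-yl]acetamide | CCCc1oc(CCCCCCCCCCC(=O)[C@H](CO)NC(C)=O)c(C)c1C | target

Total step count: 3. Longest linear sequence: 3 (1 → 5 → 8 → 12).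

## Steps most likely to fail, with fallbacks

**Step 2 (the proposed new annulation).** The ketone may bind cobalt too weakly for C–H metalation, or butanal may self-condense first. The fallback uses known chemistry. It sets out from enone 5, which is condensed with MeONH2·HCl (NaOAc, MeOH, 50 °C) to (E)-14-bromo-3-methyltetradec-2-en-4-one O-methyl oxime F1. F1 and butanal 6 are then submitted to the established oxime-ether-directed alkenyl C–H addition and cyclisation ([Cp*Co(C6H6)][B(C6F5)4]2, AcOH, 1,4-dioxane, 100 °C, or [Cp*RhCl2]2/AgSbF6). This expels O-methylhydroxylamine and comes back to the route at furan 8, at the cost of one extra step.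

**Step 3 (one-pot amide formation and Grignard addition on an unprotected N-acetyl serine unit).** Amidation may be incomplete, the magnesium salts may be poorly soluble, or the centre may partly epimerise. The fallback sets out from bromide 8 and comes back at target 12.
- N-Cbz-L-serine is converted (EDC·HCl, N-methylmorpholine, MeNHOMe·HCl, CH2Cl2, −15 °C) into the isolated carbamate Weinreb amide benzyl N-[(2S)-3-hydroxy-1-[methoxy(methyl)amino]-1-oxopropan-2-yl]carbamate F2.
- F2 is deprotonated with iPrMgCl (2 equiv) and treated with Grignard reagent 11 to give the Cbz-protected amino ketone benzyl N-[(2S)-13-(3,4-dimethyl-5-propylfuran-2-yl)-1-hydroxy-3-oxotridecan-2-yl]carbamate F3.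
- Hydrogenolysis (H2, 1 atm, Pd/C, ethyl acetate containing acetic anhydride) frees (2S)-2-amino-13-(3,4-dimethyl-5-propylfuran-2-yl)-1-hydroxytridecan-3-one F4. F4 is N-acetylated as it forms and gives 12.

**Step 1 (moisture-sensitive zirconium hydride, volatile alkyne, crude acid chloride).** The fallback sets out from acid 1 and comes back at enone 5.
- EDC·HCl and MeNHOMe·HCl (N-methylmorpholine, CH2Cl2) give 11-bromo-N-methoxy-N-methylundecanamide F5.
- Commercial 1-methyl-1-propenylmagnesium bromide (E/Z mixture, THF, −40 °C) adds to F5 to give 5 together with (Z)-14-bromo-3-methyltetradec-2-en-4-one F6.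
- The mixture is equilibrated to the more stable (E)-enone 5 with catalytic p-toluenesulfonic acid in warm toluene.

Further compounds
F1 | step 2 | (E)-14-bromo-3-methyltetradec-2-en-4-one O-methyl oxime | C/C=C(\C)C(=NOC)CCCCCCCCCCBr
F2 | step 3 | benzyl N-[(2S)-3-hydroxy-1-[methoxy(methyl)amino]-1-oxopropan-2-yl]carbamate | O=C(OCc1ccccc1)N[C@@H](CO)C(=O)N(C)OC
F3 | step 3 | benzyl N-[(2S)-13-(3,4-dimethyl-5-propylfuran-2-yl)-1-hydroxy-3-oxotridecan-2-yl]carbamate | CCCc1oc(CCCCCCCCCCC(=O)[C@H](CO)NC(=O)OCc2ccccc2)c(C)c1C
F4 | step 3 | (2S)-2-amino-13-(3,4-dimethyl-5-propylfuran-2-yl)-1-hydroxytridecan-3-one | CCCc1oc(CCCCCCCCCCC(=O)[C@H](CO)N)c(C)c1C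
F5 | step 1 | 11-bromo-N-methoxy-N-methylundecanamide | CON(C)C(=O)CCCCCCCCCCBr
F6 | step 1 | (Z)-14-bromo-3-methyltetradec-2-en-4-one | C/C=C(/C)C(=O)CCCCCCCCCCBr
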